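**Retrosynthetic overview**
- Target 6 comes from flavone diacetate 5 by cleavage of two aryl acetates.
- 5 comes from the C2-symmetric diketone diacetate 4 by closing the O1–C8a bond (dehydrogenative C–H/O–H cyclisation). Both aryl groups of 4 are the same 3-oxy-4,5-dimethoxyphenyl unit, so either ring gives the same flavone.
- 4 comes from bisphenol diketone 3 by acetylation, and 3 from a crossed Claisen condensation of ketone 1 with ester 2.
- Ring order: both benzene rings are bought intact; the γ-pyrone ring is the only ring made, in the last step.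

Assumption: the target has no stereocentre, so no stereocontrol is needed, and 1 and 2 are taken as catalogue building blocks (1 is the less common of the two; availability and price were not checked).

**Step 1**
Reactants: 1 1-(3-hydroxy-4,5-dimethoxyphenyl)ethan-1-one; 2 methyl 3-hydroxy-4,5-dimethoxybenzoate
Product: 3 1,3-bis(3-hydroxy-4,5-dimethoxyphenyl)propane-1,3-dione
Conditions: LiHMDS (4.3 equiv), THF, −78 → 50 °C; then 1 M HCl
Reagents that add atoms: none
Why: Crossed Claisen condensation, in which the pre-formed phenoxide–enolate dianion of 1 is C-acylated by the non-enolisable ester 2 (added as its lithium phenoxide) and deprotonation of the product β-diketone drives the equilibrium; no stereocentre is formed.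

**Step 2**
Reactants: 3 1,3-bis(3-hydroxy-4,5-dimethoxyphenyl)propane-1,3-dione
Product: 4 1,3-bis(3-acetoxy-4,5-dimethoxyphenyl)propane-1,3-dione (mainly the chelated enol)
Conditions: Ac2O (2.3 equiv), pyridine, 0 °C → rt
Reagents that add atoms: acetic anhydride, CC(=O)OC(C)=O
Why: Pyridine-mediated O-acetylation of the two phenols, which leaves the strongly chelated β-diketone enol untouched in the absence of DMAP (as in the preparation of curcumin diacetate) and turns each C3 oxygen into a weak π-donor, as needed for the site selectivity of step 3; no stereocentre is formed.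

**Step 3**
Reactants: 4 1,3-bis(3-acetoxy-4,5-dimethoxyphenyl)propane-1,3-dione
Product: 6 8-hydroxy-2-(3-hydroxy-4,5-dimethoxyphenyl)-6,7-dimethoxy-4H-chromen-4-one, via flavone diacetate 5 (not isolated)
Conditions: 3,6-di-tert-butyl-9-mesityl-10-phenylacridinium BF4 (5 mol%), Co(dmgH)2(py)Cl (5 mol%), MeCN/HFIP 4:1 (0.02 M), 450 nm LEDs, Ar, rt; then conc., HCl (cat.), MeOH, 50 °C
Reagents that add atoms: none
Why: Proposed new method: a photoredox acceptorless dehydrogenative C–H/O–H cyclisation of an enolised 1,3-diaryl-1,3-diketone to a γ-pyrone, in which the excited acridinium (E* about +2.1 V) oxidises one dimethoxyaryl ring to its radical cation, the distal enol oxygen adds at the ring carbon para to the coplanar 5-OMe group (C2, between the acyl carbon and the weakly donating OAc, whereas C6 is only ortho to that OMe, para to OAc and shielded by the in-plane methyl), and loss of a proton followed by cobaloxime-mediated removal of H (H2 evolution) rearomatises to chromone 5; the closest known reaction types are acridinium/cobaloxime dehydrogenative lactonisation of 2-arylbenzoic acids and para-selective arene radical-cation C–H amination, the final acid-catalysed methanolysis of the two aryl acetates is a standard transesterification, and no stereocentre is formed.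

**Compound list**
1 | 1-(3-hydroxy-4,5-dimethoxyphenyl)ethan-1-one | CC(=O)c1cc(O)c(OC)c(OC)c1 | starting material
2 | methyl 3-hydroxy-4,5-dimethoxybenzoate | COC(=O)c1cc(O)c(OC)c(OC)c1 | starting material
3 | 1,3-bis(3-hydroxy-4,5-dimethoxyphenyl)propane-1,3-dione | O=C(CC(=O)c1cc(O)c(OC)c(OC)c1)c1cc(O)c(OC)c(OC)c1 | intermediate
4 | 1,3-bis(3-acetoxy-4,5-dimethoxyphenyl)propane-1,3-dione | CC(=O)Oc1cc(cc(OC)c1OC)C(=O)CC(=O)c1cc(OC(C)=O)c(OC)c(OC)c1 | intermediate
5 | 8-acetoxy-2-(3-acetoxy-4,5-dimethoxyphenyl)-6,7-dimethoxy-4H-chromen-4-one | CC(=O)Oc1cc(-c2cc(=O)c3cc(OC)c(OC)c(OC(C)=O)c3o2)cc(OC)c1OC | intermediate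
6 | 8-hydroxy-2-(3-hydroxy-4,5-dimethoxyphenyl)-6,7-dimethoxy-4H-chromen-4-one | COc1cc(-c2cc(=O)c3cc(OC)c(OC)c(O)c3o2)cc(O)c1OC | target

**Step count**
Total steps: 3. Longest linear sequence: 3 (1 + 2 → 3 → 4 → 6).

**Steps most likely to fail**

Step 3 (the proposed new cyclisation). Risks are no ring closure, closure at C6 (giving the 6-acetoxy-7,8-dimethoxy isomer), or oxidative dimerisation at the central carbon. The fallback uses known chemistry only; it sets out from ester 2 and comes back at 6. Commercial 2-hydroxy-4,5-dimethoxyacetophenone is brominated (NBS, MeCN, 0 °C) at the only free position ortho to the phenol to give 1-(3-bromo-2-hydroxy-4,5-dimethoxyphenyl)ethan-1-one F5. Claisen condensation of F5 with 2 (LiHMDS 4.2 equiv, THF) gives 1-(3-bromo-2-hydroxy-4,5-dimethoxyphenyl)-3-(3-hydroxy-4,5-dimethoxyphenyl)propane-1,3-dione F6. Cyclodehydration (cat. H2SO4, AcOH, 100 °C) gives 8-bromo-2-(3-hydroxy-4,5-dimethoxyphenyl)-6,7-dimethoxy-4H-chromen-4-one F7. Palladium-catalysed hydroxylation of the C8–Br bond (tBuBrettPhos Pd G3, benzaldoxime, Cs2CO3, DMF, 80 °C) then delivers 6.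

Step 1 (Claisen condensation on unprotected phenols). The polyanions may be poorly soluble and the phenoxide ester sluggish. The fallback sets out from 1 and 2 and comes back at 3. Both are silylated (TBSCl, imidazole, DMF) to 1-(3-((tert-butyldimethylsilyl)oxy)-4,5-dimethoxyphenyl)ethan-1-one F1 and methyl 3-((tert-butyldimethylsilyl)oxy)-4,5-dimethoxybenzoate F2. These are condensed with only 2.2 equiv LiHMDS (THF, −78 °C → rt) to 1,3-bis(3-((tert-butyldimethylsilyl)oxy)-4,5-dimethoxyphenyl)propane-1,3-dione F3. Desilylation (TBAF, AcOH, THF, 0 °C) gives 3.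

Step 2 (phenol-selective acetylation). The enol may be partly acylated. The fallback sets out from 3 and comes back at 4. Exhaustive acetylation (Ac2O, Et3N, cat. DMAP, CH2Cl2) gives (Z)-1,3-bis(3-acetoxy-4,5-dimethoxyphenyl)-3-oxoprop-1-en-1-yl acetate F4. Morpholine (1.0 equiv, CH2Cl2, 0 °C) then removes only the enol acetate, which is a vinylogous anhydride and far more reactive than the aryl acetates, to give 4.

**Further compounds**
F1 | step 1 | 1-(3-((tert-butyldimethylsilyl)oxy)-4,5-dimethoxyphenyl)ethan-1-one | CC(=O)c1cc(O[Si](C)(C)C(C)(C)C)c(OC)c(OC)c1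
F2 | step 1 | methyl 3-((tert-butyldimethylsilyl)oxy)-4,5-dimethoxybenzoate | COC(=O)c1cc(O[Si](C)(C)C(C)(C)C)c(OC)c(OC)c1
F3 | step 1 | 1,3-bis(3-((tert-butyldimethylsilyl)oxy)-4,5-dimethoxyphenyl)propane-1,3-dione | CC(C)(C)[Si](C)(C)Oc1cc(cc(OC)c1OC)C(=O)CC(=O)c1cc(O[Si](C)(C)C(C)(C)C)c(OC)c(OC)c1
F4 | step 2 | (Z)-1,3-bis(3-acetoxy-4,5-dimethoxyphenyl)-3-oxoprop-1-en-1-yl acetate | CC(=O)O/C(=C\C(=O)c1cc(OC(C)=O)c(OC)c(OC)c1)c1cc(OC(C)=O)c(OC)c(OC)c1
F5 | step 3 | 1-(3-bromo-2-hydroxy-4,5-dimethoxyphenyl)ethan-1-one | CC(=O)c1cc(OC)c(OC)c(Br)c1O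
F6 | step 3 | 1-(3-bromo-2-hydroxy-4,5-dimethoxyphenyl)-3-(3-hydroxy-4,5-dimethoxyphenyl)propane-1,3-dione | COc1cc(C(=O)CC(=O)c2cc(O)c(OC)c(OC)c2)c(O)c(Br)c1OC
F7 | step 3 | 8-bromo-2-(3-hydroxy-4,5-dimethoxyphenyl)-6,7-dimethoxy-4H-chromen-4-one | COc1cc(-c2cc(=O)c3cc(OC)c(OC)c(Br)c3o2)cc(O)c1OC
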